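The isoflavone's pyranone ring is cut at C3: C3 carries the 4-methoxyphenyl group and is flanked by the C4 ketone carbon and by C2, a formic-acid-level carbon already bonded to O1. A benzylic phosphorus ylide therefore serves as a one-carbon linchpin. It is C-acylated by an aroyl chloride (C3–C4), and the resulting keto ylide olefinates an ortho aryl formate (C2=C3), closing the O1–C2–C3–C4–C4a–C8a ring with loss of triphenylphosphine oxide in one flask. The acyl partner is 2-(formyloxy)-3-methoxy-4-(prenyloxy)benzoyl chloride, made in five steps from methyl 2,3,4-trihydroxybenzoate with both ethers already in place, so the key step gives the target directly.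

Key step: step 6

Remark: the target has no stereocentre and no hindered axis, so it is one achiral compound and no step has to control configuration (prenyl = 3-methylbut-2-en-1-yl throughout).

Step 1
Reactants: 1 methyl 2,3,4-trihydroxybenzoate; 2 prenyl bromide (1-bromo-3-methylbut-2-ene)
Product: 3 methyl 2,3-dihydroxy-4-(prenyloxy)benzoate
Conditions: NaHCO3 (1.5 equiv), 2 (1.05 equiv), DMF, rt to 40 °C
Reagents that add atoms: none
Why: Williamson ether synthesis under weak-base control: hydrogencarbonate should ionise only the 4-OH, which is para to the ester and the most acidic, while the 2-OH is locked in a hydrogen bond to the ester carbonyl, so one equivalent of the allylic bromide should alkylate O4.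

Step 2
Reactants: 3 methyl 2,3-dihydroxy-4-(prenyloxy)benzoate
Product: 4 methyl 2-hydroxy-3-methoxy-4-(prenyloxy)benzoate
Conditions: MeI (1.1 equiv), K2CO3 (1.1 equiv), acetone, rt
Reagents that add atoms: iodomethane, CI
Why: Williamson O-methylation: of the two remaining phenols the 2-OH is chelated to the ester carbonyl and poorly nucleophilic, so one equivalent of iodomethane should methylate the free 3-OH, the usual behaviour of 2,3-dihydroxybenzoates.

Step 3
Reactants: 4 methyl 2-hydroxy-3-methoxy-4-(prenyloxy)benzoate
Product: 5 2-hydroxy-3-methoxy-4-(prenyloxy)benzoic acid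
Conditions: NaOH (4 equiv), MeOH/THF/H2O, 50 °C; then 1 M HCl to pH 3 at 0 °C, extraction
Reagents that add atoms: sodium hydroxide (its oxygen becomes the acid OH), [Na+].[OH-]
Why: Ester saponification by acyl–oxygen cleavage: the aryl methyl and aryl prenyl ethers are inert to hydroxide, and the cold, brief acidification should free the acid without acid-induced loss of the prenyl group or decarboxylation.

Step 4
Reactants: 5 2-hydroxy-3-methoxy-4-(prenyloxy)benzoic acid
Product: 6 2-(formyloxy)-3-methoxy-4-(prenyloxy)benzoic acid
Conditions: acetic formic anhydride (freshly distilled, 4 equiv), HCO2Na (0.2 equiv), THF, 0 °C to rt; short ice-water quench, extraction, toluene azeotrope, no chromatography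
Reagents that add atoms: acetic formic anhydride, CC(=O)OC=O
Why: O-Formylation of a phenol with a mixed anhydride: the formyl carbon is much more electrophilic and less hindered than the acetyl carbon, so the hindered phenol should be formylated and not acetylated, and the short cold quench returns the carboxyl group as the free acid while the aryl formate survives.

Step 5
Reactants: 6 2-(formyloxy)-3-methoxy-4-(prenyloxy)benzoic acid
Product: 7 2-(formyloxy)-3-methoxy-4-(prenyloxy)benzoyl chloride
Conditions: 1-chloro-N,N,2-trimethylprop-1-en-1-amine (1.05 equiv), CH2Cl2, 0 °C to rt; evaporation, crude 7 taken up in THF under argon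
Reagents that add atoms: 1-chloro-N,N,2-trimethylprop-1-en-1-amine, CC(C)=C(Cl)N(C)C
Why: Acid chloride formation with an α-chloroenamine: the acid adds to the keteniminium form of the reagent and chloride then displaces the amide, the acid proton ending on carbon of the amide by-product, so no HCl or base is present to attack the prenyl ether or the aryl formate.

Step 6
Reactants: 7 2-(formyloxy)-3-methoxy-4-(prenyloxy)benzoyl chloride; 8 (4-methoxybenzyl)triphenylphosphonium chloride
Product: 13 8-methoxy-3-(4-methoxyphenyl)-7-(prenyloxy)-4H-chromen-4-one (target), via ylide 9 (not isolated), via acylphosphonium chloride 10 (not isolated), via keto ylide 11 (not isolated), via oxaphosphetane 12 (not isolated)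
Conditions: 8 (2.0 equiv), n-BuLi (1.95 equiv), THF, 0 °C; ylide solution added slowly to 7 (1.0 equiv) in THF at −78 °C; then rt, then 60 °C; precipitated 8 filtered off, chromatography
Reagents that add atoms: none
Why: Proposed new method: the benzylidene ylide 9 attacks the acid chloride at carbon to give acylphosphonium salt 10 (C3–C4), a second equivalent of 9 removes the now strongly acidic benzylic proton (transylidation) to give keto ylide 11, and the ylide carbon of 11 adds to the neighbouring formyl carbonyl to give oxaphosphetane 12, which expels triphenylphosphine oxide to form C2=C3. The closest known reaction type is ylide C-acylation followed by intramolecular Wittig olefination of an ester carbonyl, which turns O-acylsalicylic acid derivatives into 2-substituted chromones; what has not been shown is an α-aryl, doubly stabilised ylide combined with a formate as the ester partner, which places the substituent at C3 and leaves C2 unsubstituted. The pyranone ring closes in a 6-exo-trig mode, the ylide carbon attacking the formate C=O whose oxygen lies outside the new ring, and no stereocentre remains in the product because the two centres of 12 are destroyed on elimination. The step needs chemoselectivity of 9 for the acid chloride over the aryl formate: this rests on the much greater electrophilicity of the acid chloride at −78 °C, on adding the ylide to 7 so that free ylide never accumulates, on using slightly less than two equivalents, and on an ylide solution free of amine or alkoxide. Once formed, 11 is too weakly basic to decarbonylate or cleave the formate, and the formyl carbon, the least hindered and most electrophilic ester carbon available, is expected to offset the low nucleophilicity of the stabilised ylide on gentle heating.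

Compound list
1 | methyl 2,3,4-trihydroxybenzoate | COC(=O)c1ccc(O)c(O)c1O | starting material
2 | prenyl bromide (1-bromo-3-methylbut-2-ene) | CC(C)=CCBr | starting material
3 | methyl 2,3-dihydroxy-4-(prenyloxy)benzoate | COC(=O)c1ccc(OCC=C(C)C)c(O)c1O | intermediate
4 | methyl 2-hydroxy-3-methoxy-4-(prenyloxy)benzoate | COC(=O)c1ccc(OCC=C(C)C)c(OC)c1O | intermediate
5 | 2-hydroxy-3-methoxy-4-(prenyloxy)benzoic acid | COc1c(O)c(C(=O)O)ccc1OCC=C(C)C | intermediate
6 | 2-(formyloxy)-3-methoxy-4-(prenyloxy)benzoic acid | COc1c(OC=O)c(C(=O)O)ccc1OCC=C(C)C | intermediate
7 | 2-(formyloxy)-3-methoxy-4-(prenyloxy)benzoyl chloride | COc1c(OC=O)c(C(=O)Cl)ccc1OCC=C(C)C | intermediate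
8 | (4-methoxybenzyl)triphenylphosphonium chloride | COc1ccc(C[P+](c2ccccc2)(c2ccccc2)c2ccccc2)cc1.[Cl-] | starting material
9 | (4-methoxybenzylidene)triphenylphosphorane | COc1ccc(C=P(c2ccccc2)(c2ccccc2)c2ccccc2)cc1 | intermediate (not isolated)
10 | {2-[2-(formyloxy)-3-methoxy-4-(prenyloxy)phenyl]-1-(4-methoxyphenyl)-2-oxoethyl}triphenylphosphonium chloride (racemic, labile CH, no configuration drawn) | COc1ccc(C(C(=O)c2ccc(OCC=C(C)C)c(OC)c2OC=O)[P+](c2ccccc2)(c2ccccc2)c2ccccc2)cc1.[Cl-] | intermediate (not isolated)
11 | 1-[2-(formyloxy)-3-methoxy-4-(prenyloxy)phenyl]-2-(4-methoxyphenyl)-2-(triphenylphosphoranylidene)ethan-1-one | COc1ccc(C(C(=O)c2ccc(OCC=C(C)C)c(OC)c2OC=O)=P(c2ccccc2)(c2ccccc2)c2ccccc2)cc1 | intermediate (not isolated)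
12 | oxaphosphetane cis-fused across C2–C3 of the chroman-4-one, P on C3 and O on C2 (racemic, relative configuration drawn) | COc1ccc([C@]23C(=O)c4ccc(OCC=C(C)C)c(OC)c4O[C@H]2OP3(c2ccccc2)(c2ccccc2)c2ccccc2)cc1 | intermediate (not isolated)
13 | 8-methoxy-3-(4-methoxyphenyl)-7-(prenyloxy)-4H-chromen-4-one | COc1ccc(-c2coc3c(OC)c(OCC=C(C)C)ccc3c2=O)cc1 | target

Total step count: 6
Longest linear sequence: 6 steps (1 → 3 → 4 → 5 → 6 → 7 → 13); 8 is commercial and its ylide is made in the flask of step 6.

Steps most likely to fail

Step 6 (proposed new method). Two processes may defeat it. The nucleophilic, basic benzylidene ylide may attack or decarbonylate the aryl formate instead of reacting only at the acid chloride. Alternatively, the doubly stabilised keto ylide may fail to add to the formate, so that the sequence stalls before ring closure. The fallback uses known chemistry, sets out from 5 and comes back at 13. Acid 5 is coupled with N,O-dimethylhydroxylamine hydrochloride (EDC, HOBt, i-Pr2NEt, CH2Cl2) to the Weinreb amide 2-hydroxy-N,3-dimethoxy-N-methyl-4-(prenyloxy)benzamide F1. Excess 4-methoxybenzylmagnesium chloride (THF, 0 °C; the first equivalent is consumed by the phenol) should then give the deoxybenzoin 1-[2-hydroxy-3-methoxy-4-(prenyloxy)phenyl]-2-(4-methoxyphenyl)ethan-1-one F2 without over-addition. Heating F2 with N,N-dimethylformamide dimethyl acetal (toluene, 90 °C) forms in the flask the enaminone (E)-3-(dimethylamino)-1-[2-hydroxy-3-methoxy-4-(prenyloxy)phenyl]-2-(4-methoxyphenyl)prop-2-en-1-one F3, which cyclises by conjugate addition of the phenol and loss of dimethylamine to 13.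

Step 4. The formyl group may be lost by hydrolysis, or by transfer to the neighbouring carboxyl group, while the free ortho acid is handled in the aqueous quench; formylation of the hindered, chelated phenol may also be incomplete. The fallback sets out from 5 and comes back at 7, so that no free acid ever carries the formate. Acid 5 is silylated at the carboxyl group only (TBSCl 1.05 equiv, imidazole, DMF, 0 °C) to tert-butyldimethylsilyl 2-hydroxy-3-methoxy-4-(prenyloxy)benzoate F4. The phenol is formylated with acetic formic anhydride under the conditions of step 4, with a non-aqueous work-up, to tert-butyldimethylsilyl 2-(formyloxy)-3-methoxy-4-(prenyloxy)benzoate F5. Oxalyl chloride with catalytic DMF (CH2Cl2, 0 °C to rt) then converts the silyl ester directly into 7 under neutral conditions, with volatile by-products only.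

Step 1. Site selectivity among the three phenols may be poor, with alkylation at O3 or double alkylation giving mixtures that are hard to separate. The fallback sets out from prenyl bromide 2 and comes back at 5; it replaces 1 by a symmetrical diol, so the only selectivity needed is that of a free over a chelated phenol. Commercial 2-methoxyresorcinol F6 is carboxylated under Kolbe–Schmitt conditions (KHCO3, CO2, water/glycerol, about 110 °C) to 2,4-dihydroxy-3-methoxybenzoic acid F7. Reaction of F7 with 2 (2.2 equiv, K2CO3, DMF, rt) alkylates the carboxylate and the non-chelated 4-OH to give prenyl 2-hydroxy-3-methoxy-4-(prenyloxy)benzoate F8. Saponification (NaOH, aqueous MeOH, then cold acidification as in step 3) gives 5.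

Further compounds
F1 | step 6 | 2-hydroxy-N,3-dimethoxy-N-methyl-4-(prenyloxy)benzamide | CON(C)C(=O)c1ccc(OCC=C(C)C)c(OC)c1O
F2 | step 6 | 1-[2-hydroxy-3-methoxy-4-(prenyloxy)phenyl]-2-(4-methoxyphenyl)ethan-1-one | COc1ccc(CC(=O)c2ccc(OCC=C(C)C)c(OC)c2O)cc1
F3 | step 6 | (E)-3-(dimethylamino)-1-[2-hydroxy-3-methoxy-4-(prenyloxy)phenyl]-2-(4-methoxyphenyl)prop-2-en-1-one | CN(C)/C=C(\c1ccc(OC)cc1)C(=O)c1ccc(OCC=C(C)C)c(OC)c1O
F4 | step 4 | tert-butyldimethylsilyl 2-hydroxy-3-methoxy-4-(prenyloxy)benzoate | COc1c(O)c(C(=O)O[Si](C)(C)C(C)(C)C)ccc1OCC=C(C)C
F5 | step 4 | tert-butyldimethylsilyl 2-(formyloxy)-3-methoxy-4-(prenyloxy)benzoate | COc1c(OC=O)c(C(=O)O[Si](C)(C)C(C)(C)C)ccc1OCC=C(C)C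
F6 | step 1 | 2-methoxyresorcinol (2-methoxybenzene-1,3-diol) | COc1c(O)cccc1O
F7 | step 1 | 2,4-dihydroxy-3-methoxybenzoic acid | COc1c(O)ccc(C(=O)O)c1O
F8 | step 1 | prenyl 2-hydroxy-3-methoxy-4-(prenyloxy)benzoate | COc1c(O)c(C(=O)OCC=C(C)C)ccc1OCC=C(C)C
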